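The vessel held equal charges of left-handed substrate and right-handed substrate with a single-handed free catalyst, and reagent was fed into it at a steady rate. I wanted the flask at 15 min.

| flask | left-handed substrate | right-handed substrate | reagent | free catalyst | impurity | remark | time |
|---|---|---|---|---|---|---|---|
| eta | 0.010 M | 0.010 M | 10 mM (fed, over 3.0 min) | 0.33 mM | 18 µM | run made earlier |  |
| beta | 0.010 M | 0.010 M | 10 mM (fed, over 3.0 min) | 0.33 mM | 70 µM | run made earlier |  |
| gamma | 0.010 M | 0.010 M | 10 mM (fed, over 3.0 min) | 0.66 mM | 35 µM | run made earlier |  |
| flask | 0.010 M | 0.010 M | 10.0 mM (fed, over 3.0 min) | 0.33 mM | 35 µM |  | 15 min |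

| run | time / min | left-handed substrate / % | right-handed substrate / % |
|---|---|---|---|
| eta | 1.00 | 47.5 | 50.2 |
| eta | 3.00 | 35.1 | 46.9 |
| eta | 6.00 | 29.8 | 42.8 |
| eta | 8.00 | 29.6 | 42.9 |
| eta | 12.0 | 29.2 | 41.9 |
| beta | 1.00 | 47.5 | 47.0 |
| beta | 2.00 | 43.3 | 46.4 |
| beta | 3.00 | 37.8 | 46.3 |
| beta | 6.00 | 32.4 | 41.1 |
| beta | 12.0 | 30.5 | 42.6 |
| gamma | 2.50 | 34.0 | 45.5 |
| gamma | 5.00 | 24.9 | 40.2 |
| gamma | 8.00 | 24.6 | 39.0 |
| gamma | 10.0 | 23.0 | 37.8 |
| gamma | 12.0 | 21.9 | 40.9 |

(each reading ± 1 percentage point)

* part of the left-handed substrate and right-handed substrate charged together that has reacted at 15 min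
* excess of left-handed product over right-handed product in the product at 15 min
* excess of right-handed substrate over left-handed substrate among what is left of the two at 15 min

- free catalyst is single-handed; left-handed substrate and right-handed substrate are mirror images of each other, charged as a racemate, each of them at the stated concentration
- the earlier runs were read with a standard deviation of 1 percentage point
- an excess is the difference of the two amounts in percent of their sum
- an excess is below zero if the other one leads

How far did it go? The reagent charge allowed a part 50.0 % of both substrates to react. The mean of the eta and beta runs at 12.0 min, whose impurity charges bracket this flask's, was 27.9 %, which I took for this flask. That is 55.8 % of what was allowed, and the eta readings barely moved after 6.00 min, so I judged that some reagent went elsewhere.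

How did the reacted part divide? Both substrates meet the same reagent and catalyst, so if each rate goes with its own substrate, the feed and the time drop out of their ratio. The eta and beta runs read 3.06, with their scatter on it, for what remains: the selectivity factor s, the logarithm of the fraction of its charge left of left-handed substrate divided by the same logarithm for right-handed substrate.

Their mean fraction of right-handed substrate left, 84.5 %, therefore gave 59.7 % of left-handed substrate and a substrate excess of 17.2 %. The earlier runs read substrates, not product. If product kept its hand, I reckoned its excess at 44.4 %.

The forecast, whose numbers differ a little from mine, gave 27.6 % reacted, a product excess of 43.5 % and a substrate excess of 16.5 %, reasoning that “The flask lies between eta and beta”.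

The simulated flask gave 28.5 % reacted, a product excess of 0.0195 % and a substrate excess of 17.8 %. Its 84 % of right-handed substrate left gives 58.7 % of left-handed substrate by s, against 59 % computed.

    left-handed product ⇌ right-handed product (k = 0.0213 s⁻¹)
    reagent + free catalyst + right-handed substrate → free catalyst + right-handed product (k = 744 L² mol⁻² s⁻¹)
    2 reagent → homo dimer (k = 1.24 L mol⁻¹ s⁻¹)
    reagent + free catalyst + left-handed substrate → free catalyst + left-handed product (k = 2310 L² mol⁻² s⁻¹)
    free catalyst + impurity → spent catalyst (k = 4930 L mol⁻¹ s⁻¹)

In this flask both catalysed steps ran while reagent stood at 33.9 % of its charge at 3.00 min and 2.99 % at 7.50 min, and half of the left-handed turnover was done by 2.48 min. Throughout, left-handed product turned into right-handed product with a forward half-life of 0.54 min, shorter than the time, and at 15.0 min the two products stood at 14.2 % and 14.2 %.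

In the neighbour flask with 0.025 M of reagent, 72 % of right-handed substrate was left, so s gives 36.6 % of left-handed substrate and an excess of 32.6 %. The computed neighbour gave 36 % and 33.0 %, with a product excess of 0.0169 %.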